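The quinone ring is read as the enol ether of a 1,2,4-trione: C2 stands at the carboxyl oxidation level and C3 is the α-carbon of the C4 ketone, so the C2–C3 bond is a Claisen retron. The key step is an intramolecular Claisen condensation that joins C3 (acetyl methyl) to C2 (ester carbon of an aryl oxoacetate) and so closes the quinone ring on the finished biaryl benzene ring; acidified methanol then methylates the 2-hydroxyquinone in the same flask. The precursor is an open benzene carrying acetyl and methyl oxoacetate arms on neighbouring carbons beside the 3,4-dimethoxyphenyl group, made from 3-bromo-5-chloroanisole by lithiation/oxalylation and two cross-couplings.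

Key step: step 4

Remark: the target has no stereocentre; the 2-hydroxyquinone formed on ring closure is written as its 2-hydroxy-1,4-dione tautomer.

Step 1
Reactants: 1 3-bromo-5-chloroanisole; 2 dimethyl oxalate
Product: 4 methyl 2-(2-bromo-6-chloro-4-methoxyphenyl)-2-oxoacetate, via aryllithium 3 (not isolated)
Conditions: LiN(i-Pr)2 (1.1 equiv), THF, −78 °C; then added to (CO2Me)2 (3 equiv), THF, −78 °C; aq. NH4Cl
Reagents that add atoms: dimethyl oxalate COC(=O)C(=O)OC
Why: Deprotonative lithiation followed by acylation of the aryllithium with an oxalate diester: the C–H flanked by bromine and chlorine (para to methoxy) is the most acidic site, and inverse addition to excess oxalate at low temperature should stop at the keto ester because the tetrahedral adduct persists until work-up.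

Step 2
Reactants: 4 methyl 2-(2-bromo-6-chloro-4-methoxyphenyl)-2-oxoacetate; 5 (3,4-dimethoxyphenyl)boronic acid
Product: 6 methyl 2-[2-chloro-6-(3,4-dimethoxyphenyl)-4-methoxyphenyl]-2-oxoacetate
Conditions: Pd(PPh3)4 (5 mol %), CsF (3 equiv), DME, 80 °C
Reagents that add atoms: (3,4-dimethoxyphenyl)boronic acid COc1ccc(B(O)O)cc1OC
Why: Suzuki–Miyaura coupling: triphenylphosphine-ligated zerovalent palladium inserts into the C–Br bond far faster than into the C–Cl bond, and anhydrous fluoride activation of the boronic acid should spare the base-sensitive keto ester.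

Step 3
Reactants: 6 methyl 2-[2-chloro-6-(3,4-dimethoxyphenyl)-4-methoxyphenyl]-2-oxoacetate; 7 tributyl(1-ethoxyethenyl)stannane
Product: 9 methyl 2-[2-acetyl-6-(3,4-dimethoxyphenyl)-4-methoxyphenyl]-2-oxoacetate, via enol ether 8 (not isolated)
Conditions: Pd2(dba)3 (2 mol %), [HP(t-Bu)3]BF4 (8 mol %), CsF (2.2 equiv), 1,4-dioxane, 100 °C; then 1 M aq. HCl, THF, rt
Reagents that add atoms: tributyl(1-ethoxyethenyl)stannane CCCC[Sn](CCCC)(CCCC)C(=C)OCC; water O
Why: Stille coupling of an aryl chloride that is activated by the ortho keto group, with a bulky electron-rich phosphine and fluoride activation of the stannane, should give enol ether 8, which dilute acid hydrolyses to the methyl ketone.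

Step 4
Reactants: 9 methyl 2-[2-acetyl-6-(3,4-dimethoxyphenyl)-4-methoxyphenyl]-2-oxoacetate
Product: 12 8-(3,4-dimethoxyphenyl)-2,6-dimethoxynaphthalene-1,4-dione, via sodium quinonolate 10 (not isolated), via hydroxyquinone 11 (not isolated)
Conditions: NaOMe (2.5 equiv), MeOH, 0 to 50 °C; then conc. H2SO4 (6 equiv), MeOH, reflux
Reagents that add atoms: methanol CO
Why: Methoxide reversibly forms the enolate of the acetyl group, whose carbon (C3) adds to the ester carbonyl of the neighbouring oxoacetate arm (C2); loss of methoxide gives the 1,2,4-trione, which is deprotonated at once to the vinylogous carboxylate 10, and this acid–base step should make the intramolecular Claisen condensation irreversible. The closest known reaction is the Dieckmann-type closure of 2-acetylphenylacetic esters to naphthalene-1,3-diols, here run one oxidation level higher at C1. The quinone ring is closed in the 6-(enolendo)-exo-trig mode. No stereocentre is formed. The step needs acylation at the ester carbon and not aldol addition to the C1 keto group: that competing closure is a strained 5-(enolendo)-exo-trig process that is reversible under alkoxide, the oxoacetate arm has no α-hydrogen and the acetyl group is the only enolisable site, so the material should drain into 10. Acidified methanol then converts the vinylogous acid 11 into its methyl ether (Fischer-type etherification of a 2-hydroxy-1,4-naphthoquinone), and under this thermodynamic control the para-quinone ether with methoxy on C2 is expected and not the ortho-quinone isomer.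

Compound list
1 | 3-bromo-5-chloroanisole (1-bromo-3-chloro-5-methoxybenzene) | COc1cc(Br)cc(Cl)c1 | starting material
2 | dimethyl oxalate | COC(=O)C(=O)OC | starting material
3 | (2-bromo-6-chloro-4-methoxyphenyl)lithium | [Li]c1c(Br)cc(OC)cc1Cl | intermediate
4 | methyl 2-(2-bromo-6-chloro-4-methoxyphenyl)-2-oxoacetate | COC(=O)C(=O)c1c(Br)cc(OC)cc1Cl | intermediate
5 | (3,4-dimethoxyphenyl)boronic acid | COc1ccc(B(O)O)cc1OC | starting material
6 | methyl 2-[2-chloro-6-(3,4-dimethoxyphenyl)-4-methoxyphenyl]-2-oxoacetate | COC(=O)C(=O)c1c(Cl)cc(OC)cc1-c1ccc(OC)c(OC)c1 | intermediate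
7 | tributyl(1-ethoxyethenyl)stannane | CCCC[Sn](CCCC)(CCCC)C(=C)OCC | starting material
8 | methyl 2-[2-(3,4-dimethoxyphenyl)-6-(1-ethoxyethenyl)-4-methoxyphenyl]-2-oxoacetate | CCOC(=C)c1cc(OC)cc(-c2ccc(OC)c(OC)c2)c1C(=O)C(=O)OC | intermediate
9 | methyl 2-[2-acetyl-6-(3,4-dimethoxyphenyl)-4-methoxyphenyl]-2-oxoacetate | COC(=O)C(=O)c1c(C(C)=O)cc(OC)cc1-c1ccc(OC)c(OC)c1 | intermediate
10 | sodium 8-(3,4-dimethoxyphenyl)-6-methoxy-1,4-dioxo-1,4-dihydronaphthalen-2-olate | [Na+].[O-]C1=CC(=O)c2cc(OC)cc(-c3ccc(OC)c(OC)c3)c2C1=O | intermediate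
11 | 8-(3,4-dimethoxyphenyl)-2-hydroxy-6-methoxynaphthalene-1,4-dione | OC1=CC(=O)c2cc(OC)cc(-c3ccc(OC)c(OC)c3)c2C1=O | intermediate
12 | 8-(3,4-dimethoxyphenyl)-2,6-dimethoxynaphthalene-1,4-dione (CNP0128574.0) | COC1=CC(=O)c2cc(OC)cc(-c3ccc(OC)c(OC)c3)c2C1=O | target

Total step count: 4. Longest linear sequence: 4 steps.

Steps most likely to fail

Step 4. The enolate may be diverted into aldol addition at the C1 keto group followed by dehydration, or methoxide may cleave the keto ester, so that closure at the ester carbon does not win. The fallback sets out from 6 and comes back to the route at 12; it removes the C1 carbonyl before ring closure and restores it afterwards. Ionic hydrogenation of 6 (Et3SiH, TFA, 50 °C) should give methyl 2-[2-chloro-6-(3,4-dimethoxyphenyl)-4-methoxyphenyl]acetate F1. Stille coupling with 7 under the conditions of step 3 should give methyl 2-[2-(3,4-dimethoxyphenyl)-6-(1-ethoxyethenyl)-4-methoxyphenyl]acetate F2 and, after dilute HCl, methyl 2-[2-acetyl-6-(3,4-dimethoxyphenyl)-4-methoxyphenyl]acetate F3. NaOMe in MeOH should then close the same C2–C3 bond by Dieckmann condensation, with no keto acceptor left to compete, giving 5-(3,4-dimethoxyphenyl)-7-methoxynaphthalene-1,3-diol F4. MeOH/HCl should methylate the 3-hydroxyl selectively to 5-(3,4-dimethoxyphenyl)-3,7-dimethoxynaphthalen-1-ol F5, and oxidation with potassium nitrosodisulfonate, K2[ON(SO3)2], at the free para position should give 12.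

Step 3. Oxidative addition into the hindered C–Cl bond may be slow, so that destannylation of 7 and decomposition of the keto ester overtake the coupling. The fallback sets out from 6 and comes back to the route at 9; it uses boron in place of tin and oxidative cleavage in place of enol ether hydrolysis. Suzuki–Miyaura coupling of 6 with commercial isopropenylboronic acid pinacol ester (Pd(OAc)2, SPhos, anhydrous K3PO4, toluene, 90 °C) should give methyl 2-[2-(3,4-dimethoxyphenyl)-4-methoxy-6-(prop-1-en-2-yl)phenyl]-2-oxoacetate F6. Lemieux–Johnson cleavage of the 1,1-disubstituted alkene (OsO4 cat., NaIO4, 2,6-lutidine, dioxane/water) should give 9.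

Step 1. The ortho,ortho'-dihaloaryllithium may lose lithium halide to an aryne, metalation may occur beside the methoxy group, or the aryllithium may add twice to the oxalate. Because this is the first step, the fallback does not branch from a route intermediate: it sets out from dimethyl oxalate 2 with a new commercial arene in place of 1, and comes back to the route at 8. The metal is placed by halogen–magnesium exchange at a pre-installed iodine instead of by deprotonation. 2,6-Dibromo-4-methoxyaniline F7 is diazotised (NaNO2, H2SO4, 0 °C) to 2,6-dibromo-4-methoxybenzenediazonium hydrogen sulfate F8, and KI (Sandmeyer-type iodination) should give 1,3-dibromo-2-iodo-5-methoxybenzene F9. i-PrMgCl·LiCl (THF, −40 °C) should exchange only the iodine to give (2,6-dibromo-4-methoxyphenyl)magnesium chloride F10, which is added to excess 2 to give methyl 2-(2,6-dibromo-4-methoxyphenyl)-2-oxoacetate F11. Suzuki–Miyaura coupling with 5 (conditions of step 2, dibromide in excess) should give methyl 2-[2-bromo-6-(3,4-dimethoxyphenyl)-4-methoxyphenyl]-2-oxoacetate F12. Stille coupling with 7 (Pd(PPh3)4, toluene, 100 °C) should give 8, which is hydrolysed to 9 as in step 3.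

Further compounds
F1 | step 4 | methyl 2-[2-chloro-6-(3,4-dimethoxyphenyl)-4-methoxyphenyl]acetate | COC(=O)Cc1c(Cl)cc(OC)cc1-c1ccc(OC)c(OC)c1
F2 | step 4 | methyl 2-[2-(3,4-dimethoxyphenyl)-6-(1-ethoxyethenyl)-4-methoxyphenyl]acetate | CCOC(=C)c1cc(OC)cc(-c2ccc(OC)c(OC)c2)c1CC(=O)OC
F3 | step 4 | methyl 2-[2-acetyl-6-(3,4-dimethoxyphenyl)-4-methoxyphenyl]acetate | COC(=O)Cc1c(C(C)=O)cc(OC)cc1-c1ccc(OC)c(OC)c1
F4 | step 4 | 5-(3,4-dimethoxyphenyl)-7-methoxynaphthalene-1,3-diol | Oc1cc(O)cc2c(-c3ccc(OC)c(OC)c3)cc(OC)cc12
F5 | step 4 | 5-(3,4-dimethoxyphenyl)-3,7-dimethoxynaphthalen-1-ol | COc1cc(O)c2cc(OC)cc(-c3ccc(OC)c(OC)c3)c2c1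
F6 | step 3 | methyl 2-[2-(3,4-dimethoxyphenyl)-4-methoxy-6-(prop-1-en-2-yl)phenyl]-2-oxoacetate | COC(=O)C(=O)c1c(C(C)=C)cc(OC)cc1-c1ccc(OC)c(OC)c1
F7 | step 1 | 2,6-dibromo-4-methoxyaniline | COc1cc(Br)c(N)c(Br)c1
F8 | step 1 | 2,6-dibromo-4-methoxybenzenediazonium hydrogen sulfate | COc1cc(Br)c([N+]#N)c(Br)c1.OS(=O)(=O)[O-]
F9 | step 1 | 1,3-dibromo-2-iodo-5-methoxybenzene | COc1cc(Br)c(I)c(Br)c1
F10 | step 1 | (2,6-dibromo-4-methoxyphenyl)magnesium chloride | COc1cc(Br)c([Mg]Cl)c(Br)c1
F11 | step 1 | methyl 2-(2,6-dibromo-4-methoxyphenyl)-2-oxoacetate | COC(=O)C(=O)c1c(Br)cc(OC)cc1Br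
F12 | step 1 | methyl 2-[2-bromo-6-(3,4-dimethoxyphenyl)-4-methoxyphenyl]-2-oxoacetate | COC(=O)C(=O)c1c(Br)cc(OC)cc1-c1ccc(OC)c(OC)c1
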